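3 questions are asked of this flask, and you answer them by counting half-lives on a ladder of times.

- cedar: left-handed substrate 0.36 M; right-handed substrate 0.36 M; coupling partner 2.19 M; free catalyst 36 mM; impurity 6.7 mM; run made earlier
- flask: left-handed substrate 0.73 M; coupling partner 2.19 M; free catalyst 36 mM; impurity 6.7 mM; right-handed substrate 0.73 M; time 25 min
cedar run (percent of the left-handed substrate and right-handed substrate together charged)

| time / min | left-handed product / % | right-handed product / % |
|---|---|---|
| 3.00 | 22 | 22 |
| 8.00 | 38 | 39 |
| 15.0 | 46 | 40 |
| 25.0 | 49 | 51 |

(scatter of a reading: 2 percentage points)
- free catalyst is single-handed; left-handed substrate and right-handed substrate are mirror images of each other, charged as a racemate, each of them at the stated concentration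
- the earlier runs were read with a standard deviation of 2 percentage points
- candidate steps: coupling partner + catalyst intermediate A -> free catalyst + left-handed product; free catalyst + left-handed substrate <-> catalyst intermediate A; left-handed product <-> right-handed product; coupling partner + catalyst intermediate B -> free catalyst + right-handed product; free catalyst + right-handed substrate <-> catalyst intermediate B; 2 free catalyst <-> resting dimer; free catalyst + impurity -> spent catalyst
- an excess is below zero if the other one leads
- excess of left-handed product over right-handed product in the product at 2.5 min
- excess of left-handed product over right-handed product in the product at 25 min
- part of the left-handed substrate and right-handed substrate charged together that has reacted at 25 min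

1. Start with the working catalyst, my name for the catalyst charge minus the impurity charge. The candidate step spends one free catalyst per impurity, so cedar and the flask both have 29.3 mM.
2. First rung: one catalyst round, the turnover time. Cedar's first reading shows 44.0% reacted at 3.00 min, so one round takes about 0.277 min.
3. Next rung: the substrate half-life, the time for the unreacted substrates to halve at full partner. Read as a pseudo-first-order loss, the same cedar reading gives 3.59 min, longer than a round, and I carry it to the flask, which has cedar's catalyst, impurity and partner charges.
4. Early time: 2.5 min is shorter than that half-life, so I reckon the flask still in its first half-life. Cedar's pair at 15.0 min differs by 6 percentage points, each reading carrying 2 points, so I can neither read a preference nor exclude one.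
5. Last rung: 25 min. The substrates are the limiting reagent, so the partner can fall to a third of its charge. Taking the half-life as inverse to the partner, the flask gets between 2.32 and 6.96 half-lives, which is my conversion bracket of 80.0% to 99.2%.

The forecast gives 0%, 0% and 91%, holding that “the catalyst shows no detectable preference for either mirror-image substrate”.

The flask gives −5.99%, 0.474% and 93.3%.

    coupling partner + catalyst intermediate A → free catalyst + left-handed product (k = 11.9 /M/min)
    free catalyst + left-handed substrate ⇌ catalyst intermediate A (K = 1.07 /M, k = 14.6 /M/min)
    left-handed product ⇌ right-handed product (k = 0.0892 /min)
    coupling partner + catalyst intermediate B → free catalyst + right-handed product (k = 5.11 /M/min)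
    free catalyst + right-handed substrate ⇌ catalyst intermediate B (K = 1.75 /M, k = 31.8 /M/min)
    2 free catalyst ⇌ resting dimer (K = 39.0 /M, k = 3.23 /M/min)
    free catalyst + impurity → spent catalyst (k = 135 /M/min)

The flask's conversion amounts to 3.90 half-lives, inside the bracket, while its early excess has the right-handed product ahead. Now take the neighbouring flask, the same recipe with 0.027 M of impurity. Its working catalyst is 9.00 mM, so, taking the half-life as inverse to working catalyst, it stretches to 11.7 min. The same count gives 0.712 to 2.14 half-lives, or 39.0% to 77.3% conversion. The neighbouring flask reaches 68.2%, with 75.0% of its catalyst spent.

(The runs stem from a simulated flask on assumed constants, and the scatter is random.)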